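**Strategy.** Ring B (C4a, C5, C6, C7, C8, C8a) is disconnected at C5–C6 and C4a–C8a. In it the tertiary carbinol C6, which carries ring C, and the angular C8a are 1,4-related, and the C6–O bond and the C8a–C1 bond point to the same face. O and C1 are therefore read as the O–C(=O) bridge of a 2-pyrone cycloadduct. One inverse-demand Diels–Alder reaction of 1,1-dimethoxyethene with a 5-bromo-3-methyl-2-pyrone that already bears the complete, silyl-protected ring C at its 6-position closes ring B, fixes C6 and C8a, and delivers C1 as lactone carbonyl and C4a as ketal. Ring A is annulated afterwards.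

Key step: step 15

Remarks on the chemistry (assumptions)
- Labels (target numbering): ring A = C1 (CHBr), C2, C3, C4 (C(OH)CH3), C4a (C–OH), C8a (C–CH3); ring B = C4a, C5, C6 (C–OH bearing ring C), C7, C8, C8a; ring C = C1′ (quaternary, on C6), C2′ (CHOH), C3′, C4′ (CHBr), C5′ (CMe2).
- RC = 4-bromo-2-(tert-butyldimethylsilyloxy)-1,5,5-trimethylcyclopentyl bonded through C1′; Br, OTBS and the bond from C1′ are mutually cis, the C1′ methyl is trans to them.
- Compounds 1, 12, 18 and 21 are taken as commercially available. The sense of induction of the chiral catalysts in steps 2 and 3 is assumed to be selectable through the catalyst enantiomer.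
- The pyrone carries a 5-bromine (removed in step 16) because a 3,6-dialkyl-2-pyrone is a poor partner for a ketene acetal. The bromine lowers the LUMO and also fixes the rotamer about the C6–C1′ bond.
- The C4a ketal is never turned into a ketone. Such a ketone would be a β-acyloxy (later β-hydroxy) ketone prone to elimination or retro-aldol cleavage of C5–C6, and a carbon nucleophile would have to enter its hindered face. Instead C4a becomes an alkene carbon and receives oxygen from the open face.

**Step 1**
Reactants: 1 4,4-dimethylcyclopent-2-en-1-one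
Product: 2 tert-butyl 5,5-dimethyl-2-oxocyclopent-3-ene-1-carboxylate (racemic; enolisable)
Conditions: LiN(i-Pr)2 (2.2 equiv), THF, −78 °C; Boc2O; aq. NH4Cl
Reagents that add atoms: di-tert-butyl dicarbonate, CC(C)(C)OC(=O)OC(=O)OC(C)(C)C
Why: Only C5 of the enone carries acidic α-hydrogens (C3 is vinylic, C4 quaternary), so the kinetic lithium enolate forms there and undergoes Claisen-type C-acylation, the second equivalent of base storing the β-keto ester as its enolate.

**Step 2**
Reactants: 2 tert-butyl 5,5-dimethyl-2-oxocyclopent-3-ene-1-carboxylate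
Product: 3 tert-butyl (1R)-1,5,5-trimethyl-2-oxocyclopent-3-ene-1-carboxylate
Conditions: MeI, CsOH·H2O, chiral N-spiro binaphthyl quaternary ammonium bromide (2 mol%), toluene, −40 °C
Reagents that add atoms: iodomethane, CI
Why: Asymmetric phase-transfer alkylation, in which the chiral ammonium enolate ion pair of the cyclic β-keto tert-butyl ester is methylated on one face, creates the quaternary stereocentre C1′, which cannot epimerise afterwards.

**Step 3**
Reactants: 3 tert-butyl (1R)-1,5,5-trimethyl-2-oxocyclopent-3-ene-1-carboxylate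
Product: 5 tert-butyl (1R)-4-hydroxy-1,5,5-trimethyl-2-oxocyclopentane-1-carboxylate (4-OH cis to the 1-methyl), via pinacol boronate 4 (not isolated)
Conditions: B2pin2, Cu(MeCN)4PF6 (5 mol%), QuinoxP* (matched enantiomer, 6 mol%), LiOtBu (10 mol%), MeOH, THF, 0 °C; then NaBO3·4H2O, THF/H2O, 25 °C
Reagents that add atoms: sodium perborate, [Na+].[O-]OB=O (oxygen of 5); bis(pinacolato)diboron, CC1(C)OB(OC1(C)C)B1OC(C)(C)C(C)(C)O1 (boron of 4)
Why: Copper-catalysed conjugate borylation places boron on the β-carbon (future C4′) from the face opposite the bulky tert-butyl ester, a preference reinforced by the matched chiral diphosphine, and the perborate oxidation replaces boron by oxygen with retention.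

**Step 4**
Reactants: 5 tert-butyl (1R)-4-hydroxy-1,5,5-trimethyl-2-oxocyclopentane-1-carboxylate
Product: 6 tert-butyl 4-acetoxy-2-hydroxy-1,5,5-trimethylcyclopentane-1-carboxylate (2-OH cis to the ester; 4-OAc trans to both)
Conditions: MeCHO (6 equiv), SmI2 (20 mol%), THF, −10 °C
Reagents that add atoms: acetaldehyde, CC=O
Why: In this Evans–Tishchenko reduction the samarium-bound hemiacetal formed from the C4′ hydroxyl and acetaldehyde transfers hydride intramolecularly to the same face of the ketone, which gives the 1,3-anti diol (new C2′–OH cis to the ester) and marks the directing oxygen as an acetate.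

**Step 5**
Reactants: 6 tert-butyl 4-acetoxy-2-hydroxy-1,5,5-trimethylcyclopentane-1-carboxylate
Product: 7 tert-butyl 4-acetoxy-2-(tert-butyldimethylsilyloxy)-1,5,5-trimethylcyclopentane-1-carboxylate
Conditions: TBSOTf, 2,6-lutidine, CH2Cl2, −78 → 0 °C
Reagents that add atoms: tert-butyldimethylsilyl trifluoromethanesulfonate, CC(C)(C)[Si](C)(C)OS(=O)(=O)C(F)(F)F
Why: Silylation with the silyl triflate and a non-nucleophilic base protects the hindered secondary alcohol and leaves acetate and tert-butyl ester untouched.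

**Step 6**
Reactants: 7 tert-butyl 4-acetoxy-2-(tert-butyldimethylsilyloxy)-1,5,5-trimethylcyclopentane-1-carboxylate
Product: 8 tert-butyl 4-hydroxy-2-(tert-butyldimethylsilyloxy)-1,5,5-trimethylcyclopentane-1-carboxylate (OTBS cis to the ester; 4-OH trans)
Conditions: K2CO3 (cat.), MeOH, 25 °C
Reagents that add atoms: none
Why: Base-catalysed transesterification removes the secondary acetate while the neopentyl tert-butyl ester and the silyl ether are inert.

**Step 7**
Reactants: 8 tert-butyl 4-hydroxy-2-(tert-butyldimethylsilyloxy)-1,5,5-trimethylcyclopentane-1-carboxylate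
Product: 9 tert-butyl 4-bromo-2-(tert-butyldimethylsilyloxy)-1,5,5-trimethylcyclopentane-1-carboxylate (Br, OTBS and ester all cis; RC–CO2t-Bu)
Conditions: PPh3, CBr4, CH2Cl2, 0 → 40 °C
Reagents that add atoms: tetrabromomethane, BrC(Br)(Br)Br
Why: In the Appel reaction bromide displaces the alkoxyphosphonium group by SN2 with inversion, which moves the C4′ substituent to the face of the silyl ether and the ester; substitution at this neopentyl-type carbon is helped by the cyclopentane ring.

**Step 8**
Reactants: 9 tert-butyl 4-bromo-2-(tert-butyldimethylsilyloxy)-1,5,5-trimethylcyclopentane-1-carboxylate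
Product: 10 RC-methanol
Conditions: i-Bu2AlH (3 equiv), CH2Cl2, −78 → 0 °C; aq. potassium sodium tartrate
Reagents that add atoms: none
Why: Hydride reduction of the ester by the electrophilic aluminium hydride runs through to the primary alcohol without touching the secondary bromide or the silyl ether.

**Step 9**
Reactants: 10 RC-methanol
Product: 11 RC-carbaldehyde
Conditions: Dess–Martin periodinane, NaHCO3, CH2Cl2, 25 °C
Reagents that add atoms: none
Why: Dess–Martin oxidation gives an aldehyde without α-hydrogen, so it can neither epimerise nor eliminate.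

**Step 10**
Reactants: 12 methyl tiglate
Product: 13 1-methoxy-2-methyl-1-(trimethylsilyloxy)buta-1,3-diene (E/Z mixture)
Conditions: LiN(i-Pr)2, DMPU, THF, −78 °C; Me3SiCl
Reagents that add atoms: chlorotrimethylsilane, C[Si](C)(C)Cl
Why: γ-Deprotonation of the enoate gives the extended lithium enolate, which is silylated on oxygen to the vinylketene silyl acetal.

**Step 11**
Reactants: 11 RC-carbaldehyde; 13 1-methoxy-2-methyl-1-(trimethylsilyloxy)buta-1,3-diene
Product: 14 methyl (E)-5-hydroxy-2-methyl-5-RC-pent-2-enoate (both C5 epimers)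
Conditions: B(C6F5)3 (20 mol%), CH2Cl2, −78 °C; then 1 M HCl
Reagents that add atoms: none
Why: In this vinylogous Mukaiyama aldol addition the activated aldehyde is attacked by the γ-carbon of the silyl dienolate to give the (E)-enoate; the new carbinol configuration is irrelevant because it is oxidised next.

**Step 12**
Reactants: 14 methyl (E)-5-hydroxy-2-methyl-5-RC-pent-2-enoate
Product: 15 methyl (E)-2-methyl-5-oxo-5-RC-pent-2-enoate
Conditions: Dess–Martin periodinane, NaHCO3, CH2Cl2, 25 °C
Reagents that add atoms: none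
Why: Dess–Martin oxidation of the secondary alcohol gives the δ-keto enoate under neutral conditions that neither isomerise the alkene nor eliminate bromide.

**Step 13**
Reactants: 15 methyl (E)-2-methyl-5-oxo-5-RC-pent-2-enoate
Product: 16 3-methyl-6-RC-2H-pyran-2-one
Conditions: DBU, toluene, 40 °C
Reagents that add atoms: none
Why: In this base-mediated enol lactonisation, deprotonation of the doubly activated methylene gives a delocalised enolate in which the enoate geometry equilibrates, and the enolate oxygen acylates intramolecularly (6-exo-trig) with loss of methoxide to give the 2-pyrone.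

**Step 14**
Reactants: 16 3-methyl-6-RC-2H-pyran-2-one
Product: 17 5-bromo-3-methyl-6-RC-2H-pyran-2-one
Conditions: NBS, MeCN, 0 → 25 °C, dark
Reagents that add atoms: N-bromosuccinimide, O=C1CCC(=O)N1Br
Why: Electrophilic bromination of the 2-pyrone occurs at C5, the only free nucleophilic ring position once C3 carries a methyl group.

**Step 15 (key step)**
Reactants: 17 5-bromo-3-methyl-6-RC-2H-pyran-2-one; 18 1,1-dimethoxyethene
Product: 19 7-bromo-5,5-dimethoxy-4-methyl-1-RC-2-oxabicyclo[2.2.2]oct-7-en-3-one (bicycle C1 = future C6, C4 = future C8a, C3 = future C1, C5 = future C4a, C6 = future C5)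
Conditions: 18 (5 equiv), K2CO3 (trace), CH2Cl2, 13 kbar, 25 °C, 72 h
Reagents that add atoms: none
Why: The electron-rich CH2 terminus of the ketene acetal attacks the electrophilic 6-position of the pyrone while the acetal carbon closes onto C3 in a concerted but asynchronous inverse-demand [4+2] cycloaddition, whose strongly negative activation volume lets it run at 25 °C so that the bicyclic lactone survives without loss of CO2. The closest known reactions are the pressure-promoted cycloadditions of 3- and 5-bromo-2-pyrones with enol ethers and ketene acetals, which give isolable 2-oxabicyclo[2.2.2]octenones with the oxygenated carbon next to the former pyrone C3. Ring B is closed as a carbocycle by suprafacial addition across the two pyrone termini (new bonds C5–C6 and C4a–C8a), and the second ring is the former pyrone ring, which gains no new bond but is folded into the O–C1(=O) bridge of the bicycle. The new stereocentres C6 and C8a are tied to each other by that bridge (C6–O and C8a–C1 necessarily cis). Their sense relative to ring C is set by the quaternary C1′: with its methyl eclipsing the 5-bromine, the C2′ silyl ether covers one pyrone face and the dienophile enters from the face flanked only by a C5′ methyl. The step needs regio- and face selectivity; the first is secured by the polarity match, reinforced by the 5-bromine, and the second by the bulky silyl ether cis to the pyrone, while endo/exo selectivity does not arise because both acetal substituents are methoxy.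

**Step 16**
Reactants: 19 7-bromo-5,5-dimethoxy-4-methyl-1-RC-2-oxabicyclo[2.2.2]oct-7-en-3-one
Product: 20 5,5-dimethoxy-4-methyl-1-RC-2-oxabicyclo[2.2.2]octan-3-one
Conditions: H2 (1 atm), Pd/C, Et3N, EtOAc, 25 °C
Reagents that add atoms: none
Why: Heterogeneous hydrogenation saturates the strained alkene and hydrogenolyses the alkenyl C–Br bond, whereas the neopentyl secondary alkyl bromide of ring C, the ketal (kept neutral by triethylamine) and the lactone do not react.

**Step 17**
Reactants: 20 5,5-dimethoxy-4-methyl-1-RC-2-oxabicyclo[2.2.2]octan-3-one; 21 ethyl prop-1-enyl ether (E/Z mixture)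
Product: 22 5-(1-ethoxy-1-methoxypropan-2-yl)-5-methoxy-4-methyl-1-RC-2-oxabicyclo[2.2.2]octan-3-one (mixture at the three new centres)
Conditions: 21 (3 equiv), BF3·OEt2 (10 mol%), CH2Cl2, −78 → −30 °C
Reagents that add atoms: none
Why: In this acetal–enol ether condensation (Mukaiyama-type addition to an oxocarbenium ion) BF3 ionises the ketal, the β-carbon of the enol ether adds, and the new oxocarbenium ion takes up the released methoxide, so C4a gains its carbon substituent without becoming a ketone; the three new centres are erased in step 19.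

**Step 18**
Reactants: 22 5-(1-ethoxy-1-methoxypropan-2-yl)-5-methoxy-4-methyl-1-RC-2-oxabicyclo[2.2.2]octan-3-one
Product: 23 1-[2-(1-ethoxy-1-methoxypropan-2-yl)-4-hydroxy-2-methoxy-1-methyl-4-RC-cyclohexyl]ethan-1-one (acetyl and 4-OH cis)
Conditions: MeLi (1.5 equiv), THF, −78 °C; aq. NH4Cl
Reagents that add atoms: methyllithium, [Li]C
Why: Nucleophilic acyl substitution on the bridged lactone stops after one addition because the tetrahedral lithium hemiketal alkoxide at this neopentyl carbonyl is stable at −78 °C; work-up releases the methyl ketone and the C6 tertiary alcohol while the acetal protects the latent aldehyde.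

**Step 19**
Reactants: 23 1-[2-(1-ethoxy-1-methoxypropan-2-yl)-4-hydroxy-2-methoxy-1-methyl-4-RC-cyclohexyl]ethan-1-one
Product: 25 6-hydroxy-4,8a-dimethyl-6-RC-6,7,8,8a-tetrahydronaphthalen-1(5H)-one (C6–OH trans to the 8a-methyl), via keto enal 24 (not isolated)
Conditions: PPTS, acetone/H2O, 40 °C; then piperidine, AcOH, toluene, 60 °C
Reagents that add atoms: none
Why: Acetal hydrolysis with β-elimination of methanol gives the enal, and an amine-catalysed intramolecular aldol condensation (6-enolexo-exo-trig; the ketone can enolise only toward its methyl group, and the enal isomers interconvert through the dienamine) closes ring A as the conjugated dienone.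

**Step 20**
Reactants: 25 6-hydroxy-4,8a-dimethyl-6-RC-6,7,8,8a-tetrahydronaphthalen-1(5H)-one
Product: 26 6-hydroxy-4,8a-dimethyl-6-RC-3,5,6,7,8,8a-hexahydronaphthalen-1(2H)-one
Conditions: H2 (1 atm), RhCl(PPh3)3 (10 mol%), benzene, 25 °C
Reagents that add atoms: none
Why: Homogeneous hydrogenation with the rhodium phosphine catalyst reduces the accessible disubstituted C2=C3 alkene and leaves the tetrasubstituted C4=C4a alkene, as in the selective reduction of steroidal dienones.

**Step 21**
Reactants: 26 6-hydroxy-4,8a-dimethyl-6-RC-3,5,6,7,8,8a-hexahydronaphthalen-1(2H)-one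
Product: 27 6-hydroxy-4,8a-dimethyl-6-RC-3,5,6,7,8,8a-hexahydronaphthalen-1-yl trifluoromethanesulfonate
Conditions: KN(SiMe3)2 (2.2 equiv), THF, −78 °C; PhNTf2
Reagents that add atoms: N-phenylbis(trifluoromethanesulfonimide), O=S(=O)(N(c1ccccc1)S(=O)(=O)C(F)(F)F)C(F)(F)F
Why: Kinetic enolisation of the ketone can only occur toward C2 (C8a is quaternary), and O-sulfonylation of the potassium enolate gives the alkenyl triflate.

**Step 22**
Reactants: 27 6-hydroxy-4,8a-dimethyl-6-RC-3,5,6,7,8,8a-hexahydronaphthalen-1-yl trifluoromethanesulfonate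
Product: 28 5-bromo-4a,8-dimethyl-2-RC-1,2,3,4,4a,7-hexahydronaphthalen-2-ol (target numbering: C1–Br, C1=C2 and C4=C4a alkenes, C6–OH)
Conditions: LiBr, [Cp*Ru(MeCN)3]OTf (5 mol%), DMI, 60 °C
Reagents that add atoms: lithium bromide, [Li+].[Br-]
Why: Ruthenium-catalysed exchange of alkenyl triflate for bromide (oxidative addition, halide exchange, reductive elimination) makes C1 an alkenyl bromide without touching the skipped diene or the tertiary alcohol.

**Step 23**
Reactants: 28 5-bromo-4a,8-dimethyl-2-RC-1,2,3,4,4a,7-hexahydronaphthalen-2-ol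
Product: 30 alkenyl bromide triol (target numbering: C1–Br, C1=C2, C4–OH cis to the 8a-methyl, C4a–OH and C6–OH trans to it), via epoxide 29 (not isolated)
Conditions: mCPBA, NaHCO3, CH2Cl2, 0 °C; then HClO4 (aq.), THF, 0 → 25 °C
Reagents that add atoms: 3-chloroperbenzoic acid, O=C(OO)c1cccc(Cl)c1; water, O
Why: Peracid epoxidation of the electron-rich tetrasubstituted alkene occurs anti to the angular methyl and syn to the hydrogen-bonding C6 hydroxyl, and acid-catalysed trans-diaxial (Fürst–Plattner) opening by water at C4, the less congested tertiary carbon, sets C4a–OH and C4–OH trans with the C4 methyl equatorial.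

**Step 24**
Reactants: 30 alkenyl bromide triol
Product: 31 2′-O-(tert-butyldimethylsilyl)neoirietetraol
Conditions: Mn(dpm)3 (10 mol%), PhSiH3, t-BuOOH, i-PrOH, 25 °C
Reagents that add atoms: none
Why: In this metal-hydride hydrogen atom transfer hydrogenation the manganese hydride gives H to C2, and the α-bromo radical at C1 then takes H axially from the face opposite the angular methyl, leaving bromine equatorial; this radical hydrogenation is known to preserve carbon–halogen bonds.

**Step 25**
Reactants: 31 2′-O-(tert-butyldimethylsilyl)neoirietetraol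
Product: 32 neoirietetraol
Conditions: HF·pyridine, pyridine, THF, 0 → 25 °C
Reagents that add atoms: none
Why: Fluoride-mediated cleavage of the silyl ether under buffered acidic conditions frees the C2′ hydroxyl without base-induced elimination of the two secondary bromides.

**Compound list**
1 | 4,4-dimethylcyclopent-2-en-1-one | CC1(C)C=CC(=O)C1 | starting material
2 | tert-butyl 5,5-dimethyl-2-oxocyclopent-3-ene-1-carboxylate (racemic) | CC1(C)C=CC(=O)C1C(=O)OC(C)(C)C | intermediate
3 | tert-butyl (1R)-1,5,5-trimethyl-2-oxocyclopent-3-ene-1-carboxylate | CC1(C)C=CC(=O)[C@]1(C)C(=O)OC(C)(C)C | intermediate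
4 | tert-butyl 1,5,5-trimethyl-2-oxo-4-(pinacolatoboryl)cyclopentane-1-carboxylate (boron cis to the 1-methyl) | CC1(C)[C@@H](B2OC(C)(C)C(C)(C)O2)CC(=O)[C@]1(C)C(=O)OC(C)(C)C | intermediate (not isolated)
5 | tert-butyl (1R)-4-hydroxy-1,5,5-trimethyl-2-oxocyclopentane-1-carboxylate (4-OH cis to the 1-methyl) | CC1(C)[C@@H](O)CC(=O)[C@]1(C)C(=O)OC(C)(C)C | intermediate
6 | tert-butyl 4-acetoxy-2-hydroxy-1,5,5-trimethylcyclopentane-1-carboxylate (2-OH cis to ester, 4-OAc trans) | CC1(C)[C@@H](OC(C)=O)C[C@H](O)[C@]1(C)C(=O)OC(C)(C)C | intermediate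
7 | tert-butyl 4-acetoxy-2-(tert-butyldimethylsilyloxy)-1,5,5-trimethylcyclopentane-1-carboxylate | CC1(C)[C@@H](OC(C)=O)C[C@H](O[Si](C)(C)C(C)(C)C)[C@]1(C)C(=O)OC(C)(C)C | intermediate
8 | tert-butyl 4-hydroxy-2-(tert-butyldimethylsilyloxy)-1,5,5-trimethylcyclopentane-1-carboxylate (4-OH trans to OTBS and ester) | CC1(C)[C@@H](O)C[C@H](O[Si](C)(C)C(C)(C)C)[C@]1(C)C(=O)OC(C)(C)C | intermediate
9 | tert-butyl 4-bromo-2-(tert-butyldimethylsilyloxy)-1,5,5-trimethylcyclopentane-1-carboxylate (all-cis; RC–CO2t-Bu) | CC1(C)[C@H](Br)C[C@H](O[Si](C)(C)C(C)(C)C)[C@]1(C)C(=O)OC(C)(C)C | intermediate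
10 | RC-methanol | CC1(C)[C@H](Br)C[C@H](O[Si](C)(C)C(C)(C)C)[C@]1(C)CO | intermediate
11 | RC-carbaldehyde | CC1(C)[C@H](Br)C[C@H](O[Si](C)(C)C(C)(C)C)[C@]1(C)C=O | intermediate
12 | methyl tiglate | C/C=C(\C)C(=O)OC | starting material
13 | 1-methoxy-2-methyl-1-(trimethylsilyloxy)buta-1,3-diene | C=CC(C)=C(OC)O[Si](C)(C)C | intermediate
14 | methyl (E)-5-hydroxy-2-methyl-5-RC-pent-2-enoate | CC1(C)[C@H](Br)C[C@H](O[Si](C)(C)C(C)(C)C)[C@]1(C)C(O)C/C=C(\C)C(=O)OC | intermediate
15 | methyl (E)-2-methyl-5-oxo-5-RC-pent-2-enoate | CC1(C)[C@H](Br)C[C@H](O[Si](C)(C)C(C)(C)C)[C@]1(C)C(=O)C/C=C(\C)C(=O)OC | intermediate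
16 | 3-methyl-6-RC-2H-pyran-2-one | CC1(C)[C@H](Br)C[C@H](O[Si](C)(C)C(C)(C)C)[C@]1(C)C2=CC=C(C)C(=O)O2 | intermediate
17 | 5-bromo-3-methyl-6-RC-2H-pyran-2-one | CC1(C)[C@H](Br)C[C@H](O[Si](C)(C)C(C)(C)C)[C@]1(C)C2=C(Br)C=C(C)C(=O)O2 | intermediate
18 | 1,1-dimethoxyethene | C=C(OC)OC | starting material
19 | 7-bromo-5,5-dimethoxy-4-methyl-1-RC-2-oxabicyclo[2.2.2]oct-7-en-3-one | CC1(C)[C@H](Br)C[C@H](O[Si](C)(C)C(C)(C)C)[C@]1(C)[C@@]2(O3)C(Br)=C[C@](C)(C3=O)C(OC)(OC)C2 | intermediate
20 | 5,5-dimethoxy-4-methyl-1-RC-2-oxabicyclo[2.2.2]octan-3-one | CC1(C)[C@H](Br)C[C@H](O[Si](C)(C)C(C)(C)C)[C@]1(C)[C@@]2(O3)CC[C@](C)(C3=O)C(OC)(OC)C2 | intermediate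
21 | ethyl prop-1-enyl ether (E/Z mixture) | CC=COCC | starting material
22 | 5-(1-ethoxy-1-methoxypropan-2-yl)-5-methoxy-4-methyl-1-RC-2-oxabicyclo[2.2.2]octan-3-one | CC1(C)[C@H](Br)C[C@H](O[Si](C)(C)C(C)(C)C)[C@]1(C)[C@@]2(O3)CC[C@](C)(C3=O)C(OC)(C(C)C(OC)OCC)C2 | intermediate
23 | 1-[2-(1-ethoxy-1-methoxypropan-2-yl)-4-hydroxy-2-methoxy-1-methyl-4-RC-cyclohexyl]ethan-1-one | CC1(C)[C@H](Br)C[C@H](O[Si](C)(C)C(C)(C)C)[C@]1(C)[C@@]2(O)CC[C@](C)(C(C)=O)C(OC)(C(C)C(OC)OCC)C2 | intermediate
24 | 2-(2-acetyl-5-hydroxy-2-methyl-5-RC-cyclohexylidene)propanal (E/Z) | CC1(C)[C@H](Br)C[C@H](O[Si](C)(C)C(C)(C)C)[C@]1(C)[C@@]2(O)CC[C@](C)(C(C)=O)C(=C(C)C=O)C2 | intermediate (not isolated)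
25 | 6-hydroxy-4,8a-dimethyl-6-RC-6,7,8,8a-tetrahydronaphthalen-1(5H)-one | CC1(C)[C@H](Br)C[C@H](O[Si](C)(C)C(C)(C)C)[C@]1(C)[C@@]2(O)CC[C@]3(C)C(=O)C=CC(C)=C3C2 | intermediate
26 | 6-hydroxy-4,8a-dimethyl-6-RC-3,5,6,7,8,8a-hexahydronaphthalen-1(2H)-one | CC1(C)[C@H](Br)C[C@H](O[Si](C)(C)C(C)(C)C)[C@]1(C)[C@@]2(O)CC[C@]3(C)C(=O)CCC(C)=C3C2 | intermediate
27 | 6-hydroxy-4,8a-dimethyl-6-RC-3,5,6,7,8,8a-hexahydronaphthalen-1-yl trifluoromethanesulfonate | CC1(C)[C@H](Br)C[C@H](O[Si](C)(C)C(C)(C)C)[C@]1(C)[C@@]2(O)CC[C@]3(C)C(OS(=O)(=O)C(F)(F)F)=CCC(C)=C3C2 | intermediate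
28 | 5-bromo-4a,8-dimethyl-2-RC-1,2,3,4,4a,7-hexahydronaphthalen-2-ol | CC1(C)[C@H](Br)C[C@H](O[Si](C)(C)C(C)(C)C)[C@]1(C)[C@@]2(O)CC[C@]3(C)C(Br)=CC[C@]4(C)O[C@]34C2 is 29; 28 is CC1(C)[C@H](Br)C[C@H](O[Si](C)(C)C(C)(C)C)[C@]1(C)[C@@]2(O)CC[C@]3(C)C(Br)=CCC(C)=C3C2 | intermediate
29 | C4–C4a epoxide of 28 (oxygen anti to the 8a-methyl) | CC1(C)[C@H](Br)C[C@H](O[Si](C)(C)C(C)(C)C)[C@]1(C)[C@@]2(O)CC[C@]3(C)C(Br)=CC[C@]4(C)O[C@]34C2 | intermediate (not isolated)
30 | alkenyl bromide triol (C1–Br, C1=C2; C4–OH, C4a–OH, C6–OH as in the target) | CC1(C)[C@H](Br)C[C@H](O[Si](C)(C)C(C)(C)C)[C@]1(C)[C@@]2(O)CC[C@]3(C)C(Br)=CC[C@@](C)(O)[C@@]3(O)C2 | intermediate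
31 | 2′-O-(tert-butyldimethylsilyl)neoirietetraol | CC1(C)[C@H](Br)C[C@H](O[Si](C)(C)C(C)(C)C)[C@]1(C)[C@@]2(O)CC[C@]3(C)[C@@H](Br)CC[C@@](C)(O)[C@@]3(O)C2 | intermediate
32 | neoirietetraol | CC1(C)[C@H](Br)C[C@H](O)[C@]1(C)[C@@]1(O)CC[C@]2(C)[C@@H](Br)CC[C@@](C)(O)[C@@]2(O)C1 | target

(In line 28 the SMILES of 28 is the second string, CC1(C)[C@H](Br)C[C@H](O[Si](C)(C)C(C)(C)C)[C@]1(C)[C@@]2(O)CC[C@]3(C)C(Br)=CCC(C)=C3C2; the first string in that line is the epoxide 29.)

**Totals and risks**
Total step count: 25. Longest linear sequence: 24 steps (steps 1–9 and 11–25; step 10 is a one-step side branch).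

Steps most likely to fail:

1. Step 15. The dienophile may not discriminate well enough between the two pyrone faces, and addition next to the quaternary C1′ may be slow, so the lactone epimeric at C6/C8a would form as well. Fallback (change of the face-controlling element): set out from 17. HF·pyridine removes the silyl group to give hydroxy pyrone F1. i-Pr3SiOTf/2,6-lutidine gives the triisopropylsilyl ether F2, a larger shield over the face that must stay closed. Cycloaddition with 18 at 13 kbar gives the cycloadduct F3. Bu4NF/AcOH then gives the hydroxy lactone F4, and TBSOTf/2,6-lutidine returns to the route at 19.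

2. Step 17. The hindered oxocarbenium ion at C4a may lose a proton to a methyl enol ether, and the propenyl ether may oligomerise, so that no C4–C4a bond forms. Fallback (the bond is made intramolecularly): set out from 20. But-1-enyllithium (from 1-bromobut-1-ene and t-BuLi, −78 °C) opens the lactone to the hydroxy enone ketal F5. Me3SiOTf/i-Pr2NEt then forms the silyl dienol ether and ionises the ketal in the same flask, so that the γ-carbon closes ring A (vinylogous Mukaiyama addition to the ketal). DBU expels methanol and K2CO3/MeOH removes the silyl group from O6, which returns to the route at 25.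

3. Step 7. Elimination to the cyclopentene or methyl migration may outrun substitution at the neopentyl C4′, whose backside is flanked by the silyl ether and the ester. Fallback (the C–Br stereocentre is set by hydrogen delivery instead of bromide delivery): set out from 8. Dess–Martin oxidation gives the ketone F6. P(OPh)3/Br2/Et3N (CH2Cl2, −60 → 25 °C) converts it into the alkenyl bromide F7; enolisation is possible only toward C3′. Hydrogen atom transfer hydrogenation (Mn(dpm)3, PhSiH3, t-BuOOH, i-PrOH) should deliver hydrogen to C4′ from the open face opposite silyl ether and ester, which returns to the route at 9.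

**Further compounds**
F1 | step 15 | 5-bromo-6-(4-bromo-2-hydroxy-1,5,5-trimethylcyclopentyl)-3-methyl-2H-pyran-2-one (ring C configured as in RC) | CC1(C)[C@H](Br)C[C@H](O)[C@]1(C)C2=C(Br)C=C(C)C(=O)O2
F2 | step 15 | triisopropylsilyl ether of F1 | CC1(C)[C@H](Br)C[C@H](O[Si](C(C)C)(C(C)C)C(C)C)[C@]1(C)C2=C(Br)C=C(C)C(=O)O2
F3 | step 15 | triisopropylsilyl analogue of 19 | CC1(C)[C@H](Br)C[C@H](O[Si](C(C)C)(C(C)C)C(C)C)[C@]1(C)[C@@]2(O3)C(Br)=C[C@](C)(C3=O)C(OC)(OC)C2
F4 | step 15 | 2′-hydroxy analogue of 19 | CC1(C)[C@H](Br)C[C@H](O)[C@]1(C)[C@@]2(O3)C(Br)=C[C@](C)(C3=O)C(OC)(OC)C2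
F5 | step 17 | 1-(4-hydroxy-2,2-dimethoxy-1-methyl-4-RC-cyclohexyl)pent-2-en-1-one (acyl group and 4-OH cis) | CC1(C)[C@H](Br)C[C@H](O[Si](C)(C)C(C)(C)C)[C@]1(C)[C@@]2(O)CC[C@](C)(C(=O)C=CCC)C(OC)(OC)C2
F6 | step 7 | tert-butyl 2-(tert-butyldimethylsilyloxy)-1,5,5-trimethyl-4-oxocyclopentane-1-carboxylate (OTBS cis to ester) | CC1(C)C(=O)C[C@H](O[Si](C)(C)C(C)(C)C)[C@]1(C)C(=O)OC(C)(C)C
F7 | step 7 | tert-butyl 4-bromo-2-(tert-butyldimethylsilyloxy)-1,5,5-trimethylcyclopent-3-ene-1-carboxylate (OTBS cis to ester) | CC1(C)C(Br)=C[C@H](O[Si](C)(C)C(C)(C)C)[C@]1(C)C(=O)OC(C)(C)C
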